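## Retrosynthetic overview

1. Target 9 ⇐ (13S)-3β,8α,15-triacetoxylabdane 7 by loss of AcOH across C7–C8 (last step, a new catalyst-controlled elimination); 7 is made in the same flask by acetylating alcohol 6.
2. C13 stereocentre ⇐ hydroxyl-directed asymmetric hydrogenation of the E-allylic alcohol 5.
3. C15–O bond ⇐ [3,3] transposition of the tertiary allylic acetate in 3 (C13–O becomes C15–O).
4. C3–O bond (key step) ⇐ site- and stereoselective enzymatic C–H hydroxylation of (−)-sclareol 1, which sets C3 as S.
5. No ring is formed: rings A and B and the C5, C9 and C10 stereocentres are taken intact from sclareol.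

Assumption: (−)-sclareol, a bulk diterpene of the fragrance industry, counts as a cheap commercial starting material. Labdane numbering is used throughout (C3 = acetoxy-bearing carbon of ring A, C7=C8 = olefin of ring B, C13 = side-chain methine, C15 = terminal CH2O).

## Route

Step 1
Reactants: 1 (−)-sclareol [(13R)-labd-14-ene-8α,13-diol]
Product: 2 3β-hydroxysclareol [(13R)-labd-14-ene-3β,8α,13-triol]
Conditions: C3-selective engineered cytochrome P450 BM3 (CYP102A1) variant of the MERO1 type (E. coli lysate), phosphite dehydrogenase, NADP+ (cat.), Na2HPO3, air, potassium phosphate buffer pH 8, 25 °C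
Reagents that add atoms: dioxygen, O=O
Why: The engineered P450 holds the labdane with ring A over the haem and hydroxylates the equatorial 3β C–H by hydrogen abstraction and oxygen rebound with retention (enzymatic C–H hydroxylation, known for sclareol and sclareolide with this enzyme family), which makes the key C3–O bond and sets C3 as S while the vinyl group and both tertiary alcohols are left alone.

Step 2
Reactants: 2 3β-hydroxysclareol
Product: 3 (13R)-3β,8α,13-triacetoxylabd-14-ene
Conditions: AcCl, PhNMe2, CH2Cl2, 0 °C to rt
Reagents that add atoms: acetyl chloride, CC(=O)Cl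
Why: Acetyl chloride with a dialkylaniline base (O-acylation) esterifies the secondary and both hindered tertiary hydroxyls without ionising the tertiary allylic centre, as in the standard preparation of sclareol diacetate, and no stereocentre changes.

Step 3
Reactants: 3 (13R)-3β,8α,13-triacetoxylabd-14-ene
Product: 5 (13E)-3β,8α-diacetoxylabd-13-en-15-ol, via (13E)-triacetate 4 (not isolated)
Conditions: PdCl2(MeCN)2 (5 mol %), THF, rt; then K2CO3 (0.3 equiv), MeOH, 0 °C; E isomer separated from the minor Z isomer on AgNO3–silica
Reagents that add atoms: none
Why: Divalent palladium activates the vinyl group and the C13 acetate closes onto C15 through a six-membered acetoxonium (cyclisation-induced [3,3] allylic ester transposition), which makes the C15–O bond and the E-major trisubstituted olefin, after which methoxide transesterifies only the unhindered primary allylic acetate because the neopentyl-type 3β-acetate and the tertiary 8α-acetate react far more slowly; no stereocentre is formed.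

Step 4
Reactants: 5 (13E)-3β,8α-diacetoxylabd-13-en-15-ol
Product: 6 (13S)-3β,8α-diacetoxylabdan-15-ol
Conditions: Ru(OAc)2[(R)-BINAP] (1 mol %), H2 (50 atm), MeOH–CH2Cl2, 25 °C
Reagents that add atoms: none
Why: Noyori hydroxyl-directed asymmetric hydrogenation, in which the C15 hydroxyl binds ruthenium and the (R)-BINAP complex adds H2 to the face of the E olefin that gives 13S (the geraniol to (S)-citronellol correlation, same substituent pattern and same CIP order), under catalyst control with the esters inert.

Step 5
Reactants: 6 (13S)-3β,8α-diacetoxylabdan-15-ol
Product: 9 (13S)-3β,15-diacetoxylabd-7-ene (CNP0251773.1), via labdane triacetate 7 (not isolated), via exocyclic alkene 8 (not isolated)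
Conditions: Ac2O (1.2 equiv), (R)-3,3′-bis(2,4,6-triisopropylphenyl)-1,1′-binaphthyl-2,2′-diyl N-triflylphosphoramide (5 mol %), toluene, 0 °C, then 45 °C
Reagents that add atoms: acetic anhydride, CC(=O)OC(C)=O
Why: Proposed new method: a confined Brønsted acid catalysed, regioselective E1 dehydroacetoxylation with exo-to-endo funnelling that forms the C7=C8 double bond of ring B, in which the acid first catalyses O-acetylation of the primary alcohol and then ionises the tertiary equatorial C8 acetate to a contact ion pair whose bulky phosphoramide anion is the only base, so that the exposed axial 7α-H and the C17 methyl hydrogens are removed but the buried tertiary 9α-H (flanked by quaternary C10 and the side chain) is not, while the exocyclic alkene 8 formed alongside is re-protonated at its unhindered CH2 terminus and recycled through the same cation until it has drained into the Δ7 olefin, whose ring carbon C7 the confined acid protonates far more slowly, so the tetrasubstituted Δ8(9) isomer is not reached; the closest known reaction types are the TsOH or H2SO4 dehydrations of 8α-oxygenated labdanes and drimanes (which give Δ7/Δ8/exocyclic mixtures) and confined chiral acid control of carbocation deprotonation in cation–olefin cyclisations, and no stereocentre is created or touched.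

## Compound list

1 | (−)-sclareol, (13R)-labd-14-ene-8α,13-diol | C=C[C@](C)(O)CC[C@H]1[C@](C)(O)CC[C@H]2C(C)(C)CCC[C@]12C | starting material
2 | 3β-hydroxysclareol, (13R)-labd-14-ene-3β,8α,13-triol | C=C[C@](C)(O)CC[C@H]1[C@](C)(O)CC[C@H]2C(C)(C)[C@@H](O)CC[C@]12C | intermediate
3 | (13R)-3β,8α,13-triacetoxylabd-14-ene | C=C[C@](C)(OC(C)=O)CC[C@H]1[C@](C)(OC(C)=O)CC[C@H]2C(C)(C)[C@@H](OC(C)=O)CC[C@]12C | intermediate
4 | (13E)-3β,8α,15-triacetoxylabd-13-ene | CC(=O)OC/C=C(\C)CC[C@H]1[C@](C)(OC(C)=O)CC[C@H]2C(C)(C)[C@@H](OC(C)=O)CC[C@]12C | intermediate (not isolated)
5 | (13E)-3β,8α-diacetoxylabd-13-en-15-ol | OC/C=C(\C)CC[C@H]1[C@](C)(OC(C)=O)CC[C@H]2C(C)(C)[C@@H](OC(C)=O)CC[C@]12C | intermediate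
6 | (13S)-3β,8α-diacetoxylabdan-15-ol | OCC[C@@H](C)CC[C@H]1[C@](C)(OC(C)=O)CC[C@H]2C(C)(C)[C@@H](OC(C)=O)CC[C@]12C | intermediate
7 | (13S)-3β,8α,15-triacetoxylabdane | CC(=O)OCC[C@@H](C)CC[C@H]1[C@](C)(OC(C)=O)CC[C@H]2C(C)(C)[C@@H](OC(C)=O)CC[C@]12C | intermediate (not isolated)
8 | (13S)-3β,15-diacetoxylabd-8(17)-ene | CC(=O)OCC[C@@H](C)CC[C@H]1C(=C)CC[C@H]2C(C)(C)[C@@H](OC(C)=O)CC[C@]12C | intermediate (not isolated)
9 | (13S)-3β,15-diacetoxylabd-7-ene, CNP0251773.1 | CC(=O)OCC[C@@H](C)CC[C@H]1C(C)=CC[C@H]2C(C)(C)[C@@H](OC(C)=O)CC[C@]12C | target

## Step count and risks

Total step count: 5. Longest linear sequence: 5.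

**Step 5 (the proposed new elimination).** The risks are incomplete funnelling (residual 8), some Δ8(9) olefin, or hydride and methyl shifts from the C8 cation. The (S) enantiomer of the acid is the first variable to screen, since the regiochemical argument rests on confinement and not on the sense of chirality. The fallback uses known chemistry only; it sets out from 6 and comes back to the route at 9, passing the route's own compound 8. LiAlH4 in THF removes both acetates of 6 to give (13S)-labdane-3β,8α,15-triol F1. Ac2O in pyridine at rt then acetylates only the secondary and primary hydroxyls, giving (13S)-3β,15-diacetoxylabdan-8α-ol F2. SOCl2 in pyridine and CH2Cl2 at −78 °C dehydrates the equatorial tertiary alcohol through its chlorosulfite; anti elimination can reach only the C17 methyl hydrogens, so the exocyclic alkene 8 is the main product. Radical isomerisation with chloro[(R,R)-N,N′-bis(3,5-di-tert-butylsalicylidene)-1,2-cyclohexanediaminato]cobalt (3 mol %) and PhSiH3 in benzene at rt then moves the double bond into ring B: hydrogen-atom transfer to the CH2 terminus gives the C8 radical, and hydrogen is taken back from the less hindered C7, giving 9.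

**Step 3 (transposition and selective methanolysis).** The risk is a modest E:Z ratio, because the methyl and CH2 groups on C13 differ little in size. The fallback replaces reliance on olefin geometry by stereodivergent catalyst pairing; it sets out from 3 and comes back at 6. The same protocol is run on 3 and the Z fraction, (13Z)-3β,8α-diacetoxylabd-13-en-15-ol F3, is collected. F3 is hydrogenated with the enantiomeric catalyst Ru(OAc)2[(S)-BINAP] (H2 50 atm, MeOH, 25 °C), which adds to the opposite face of the reversed olefin geometry and gives the same 13S alcohol 6 (the nerol to (S)-citronellol correlation). Both geometric isomers then feed the route.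

**Step 1 (enzymatic hydroxylation).** The risks are enzyme supply, low substrate loading and minor hydroxylation at other ring positions. The fallback replaces the engineered cell-free enzyme by whole-organism fermentation; it sets out from 1 and comes back at 2. Sclareol is fed to a growing culture of a wild-type fungus chosen from a screening panel for 3β-hydroxylation, a known biotransformation that gives 3β-hydroxysclareol as the main metabolite, and 2 is isolated by extraction and chromatography. No new compound is made.

Further compounds
F1 | step 5 | (13S)-labdane-3β,8α,15-triol | OCC[C@@H](C)CC[C@H]1[C@](C)(O)CC[C@H]2C(C)(C)[C@@H](O)CC[C@]12C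
F2 | step 5 | (13S)-3β,15-diacetoxylabdan-8α-ol | CC(=O)OCC[C@@H](C)CC[C@H]1[C@](C)(O)CC[C@H]2C(C)(C)[C@@H](OC(C)=O)CC[C@]12C
F3 | step 3 | (13Z)-3β,8α-diacetoxylabd-13-en-15-ol | OC/C=C(/C)CC[C@H]1[C@](C)(OC(C)=O)CC[C@H]2C(C)(C)[C@@H](OC(C)=O)CC[C@]12C
F0 | step 1 | none | none
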